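**Assumption:** the acyl chain is read as 36 carbons with the carbonyl carbon counted (hexatriacontanoyl). The molecule has no stereocentre and no double-bond geometry, so nothing stereochemical has to be set. A different chain count would change only the length of bromide 2.

## Retrosynthetic overview

1. Key disconnection at C11–C12 and C12–C13 of the acyl chain (C1 = carbonyl carbon). C12 comes from C2 of 1,3-dithiane (1), a masked formyl/acyl anion used as a CH2 dianion. It is alkylated twice in one flask, by 1-bromotetracosane (2, C13–C36) and by 11-bromoundecanoic acid (3, C1–C11, as its lithium carboxylate), through in-flask species 4 to 8, to give dithiane acid 9.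
2. C–S disconnection: reductive desulfurization of 9 gives the unbranched C36 acid 10.
3. Ester C–O disconnection: 10 plus tyrosol (11) gives target 12, acylating only the aliphatic OH, with no protecting groups.
4. Rings: none is built. The benzene ring is bought in 11, and the dithiane ring of 1 is only an auxiliary that is destroyed in the desulfurization.

## Route

Step 1
Reactants: 1 1,3-dithiane; 2 1-bromotetracosane; 3 11-bromoundecanoic acid
Product: 9 11-(2-tetracosyl-1,3-dithian-2-yl)undecanoic acid, via 2-lithio-1,3-dithiane 4 (not isolated), via 2-tetracosyl-1,3-dithiane 5 (not isolated), via 2-lithio-2-tetracosyl-1,3-dithiane 6 (not isolated), via lithium 11-bromoundecanoate 7 (not isolated), via lithium 11-(2-tetracosyl-1,3-dithian-2-yl)undecanoate 8 (not isolated)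
Conditions: (a) 1, n-BuLi (1.0 equiv), THF, −30 °C, 2 h; (b) 2 (1.0 equiv) in THF, −30 → 25 °C, 12 h; (c) n-BuLi (1.05 equiv), −20 → 0 °C, 3 h; (d) 7 [separate flask: 3 (1.1 equiv), LiN(SiMe3)2 (1.1 equiv), THF–DMPU, 0 °C], 0 → 25 °C, 16 h; (e) aq. HCl to pH 2
Reagents that add atoms: none
Why: Corey–Seebach umpolung used as a one-flask linchpin coupling: C2 of the dithiane (a formaldehyde carbon, normally electrophilic) is lithiated twice and displaces bromide from two electrophilic primary carbons in turn (SN2). The lithium carboxylate of 7 is inert to the hindered dithianyl anion, so no protecting group is needed, and no stereocentre is formed.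

Step 2
Reactants: 9 11-(2-tetracosyl-1,3-dithian-2-yl)undecanoic acid
Product: 10 hexatriacontanoic acid
Conditions: Raney Ni (W-2, large excess), EtOH–THF 1:1, reflux, 6 h; hot filtration, then recrystallization from toluene
Reagents that add atoms: none
Why: Mozingo-type hydrogenolysis of the four C–S bonds on hydrogen-loaded Raney Ni turns the masked carbonyl carbon into a plain CH2; the carboxylic acid is untouched and no stereocentre is involved.

Step 3
Reactants: 10 hexatriacontanoic acid; 11 tyrosol [2-(4-hydroxyphenyl)ethanol] (3 equiv)
Product: 12 2-(4-hydroxyphenyl)ethyl hexatriacontanoate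
Conditions: TsOH·H2O (10 mol%), toluene, reflux, Dean–Stark, 12 h; hot-water wash to remove excess 11, then recrystallization
Reagents that add atoms: none
Why: Fischer esterification driven by azeotropic water removal. Under acid catalysis the phenolic OH is a far poorer nucleophile and aryl esters are disfavoured at equilibrium, so only the primary alcohol is acylated; no stereocentre is formed.

## Compound list

1 | 1,3-dithiane | C1CSCSC1 | starting material
2 | 1-bromotetracosane | CCCCCCCCCCCCCCCCCCCCCCCCBr | starting material
3 | 11-bromoundecanoic acid | OC(=O)CCCCCCCCCCBr | starting material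
4 | 2-lithio-1,3-dithiane | [Li]C1SCCCS1 | intermediate
5 | 2-tetracosyl-1,3-dithiane | CCCCCCCCCCCCCCCCCCCCCCCCC1SCCCS1 | intermediate
6 | 2-lithio-2-tetracosyl-1,3-dithiane | CCCCCCCCCCCCCCCCCCCCCCCCC1([Li])SCCCS1 | intermediate
7 | lithium 11-bromoundecanoate | [Li+].[O-]C(=O)CCCCCCCCCCBr | intermediate
8 | lithium 11-(2-tetracosyl-1,3-dithian-2-yl)undecanoate | [Li+].[O-]C(=O)CCCCCCCCCCC1(CCCCCCCCCCCCCCCCCCCCCCCC)SCCCS1 | intermediate
9 | 11-(2-tetracosyl-1,3-dithian-2-yl)undecanoic acid | OC(=O)CCCCCCCCCCC1(CCCCCCCCCCCCCCCCCCCCCCCC)SCCCS1 | intermediate
10 | hexatriacontanoic acid | CCCCCCCCCCCCCCCCCCCCCCCCCCCCCCCCCCCC(=O)O | intermediate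
11 | tyrosol [2-(4-hydroxyphenyl)ethanol] | OCCc1ccc(O)cc1 | starting material
12 | 2-(4-hydroxyphenyl)ethyl hexatriacontanoate | CCCCCCCCCCCCCCCCCCCCCCCCCCCCCCCCCCCC(=O)OCCc1ccc(O)cc1 | target

## Step count and risk

Total step count: 3. Longest linear sequence: 3.

The route has only three steps, so all three are listed, most risky first.

**Step 1.** Risks: the waxy C24 species and the lithium carboxylate dissolve poorly; the second lithiation may be incomplete in the same flask; E2 may compete on the bromo-carboxylate. The fallback sets out from 3 and from 5 (made by parts a and b of step 1, this time isolated and recrystallised) and comes back to the route at 9. Acid 3 is treated with isobutene and catalytic H2SO4 in CH2Cl2 to give tert-butyl 11-bromoundecanoate F1, a neutral, soluble electrophile. Pure 5 is lithiated on its own (n-BuLi, THF, −20 °C) and alkylated with F1 in THF–DMPU at −78 → 0 °C to give tert-butyl 11-(2-tetracosyl-1,3-dithian-2-yl)undecanoate F2. CF3CO2H in CH2Cl2 then removes the tert-butyl group and delivers 9.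

**Step 2.** Risks: incomplete desulfurization, or loss of the fatty acid on the nickel surface. The fallback sets out from 9 and comes back at 10, replacing hydrogenolysis by unmasking and deoxygenation. The dithiane is hydrolysed with MeI and CaCO3 in aqueous MeCN–THF at 50 °C to give 12-oxohexatriacontanoic acid F3. F3 is then reduced under Huang-Minlon Wolff–Kishner conditions (N2H4·H2O, KOH, diethylene glycol, 130 → 200 °C, then HCl work-up) to 10. Any methyl ester formed by MeI is saponified in the same operation.

**Step 3.** Risks: slow esterification of the poorly soluble C36 acid, or acid-promoted side reactions of tyrosol. The fallback sets out from 10 and comes back at 12, activating the acid instead of relying on equilibrium. Acid 10 is converted with oxalyl chloride and catalytic DMF in warm toluene into hexatriacontanoyl chloride F4. F4 is added to 11 in dimethyl carbonate–THF at 40 °C without base, where the neutral phenol reacts much more slowly than the primary alcohol, giving 12 directly.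

## Further compounds

F1 | step 1 | tert-butyl 11-bromoundecanoate | CC(C)(C)OC(=O)CCCCCCCCCCBr
F2 | step 1 | tert-butyl 11-(2-tetracosyl-1,3-dithian-2-yl)undecanoate | CC(C)(C)OC(=O)CCCCCCCCCCC1(CCCCCCCCCCCCCCCCCCCCCCCC)SCCCS1
F3 | step 2 | 12-oxohexatriacontanoic acid | OC(=O)CCCCCCCCCCC(=O)CCCCCCCCCCCCCCCCCCCCCCCC
F4 | step 3 | hexatriacontanoyl chloride | CCCCCCCCCCCCCCCCCCCCCCCCCCCCCCCCCCCC(=O)Cl
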